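Locants (carotenoid style): hydroxy-β-ring C1–C6, chain C7–C15 then C15'–C7', hydroxy-ε-ring C1'–C6', lactone carbonyl C19'; TBS = tert-butyldimethylsilyl.
Cuts, in retrosynthetic order: the two O–Si bonds; the C10–C11 diene single bond together with C9–CH3; C11=C12; C11'=C12'; C8'–C9'; C6'–C7'; and on the other side C9≡C10 and C6–C7.
Enabling feature: the β-ring end is ring–C7H=C8H–C9(CH3)=C10H–, an E-trisubstituted, methyl-branched alkene whose hydrogen-bearing carbon C10 is one end of the bond to be made; this is the retron of a syn-methylmetalation of the terminal enyne ring–CH=CH–C≡CH, so C10 is born as a carbon–metal centre and is coupled in the same flask to C11 of an (E)-iodoalkene that already carries the Z-ylidenebutenolide.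
Forward order (all three rings are bought as rings): fragment 1 = actinol → ring enol triflate → Heck (C6–C7) → terminal enyne; fragment 2 = ketoisophorone → epoxide → Wharton → Johnson–Claisen (C6'–C7') → Negishi with 3-bromobutenolide (C8'–C9') → ylidenation with the C10 trienedial (C11'=C12') → Takai (C11=C12); then union (C9–CH3 and C10–C11) and desilylation.
Stereochemistry: C3 from (4R,6R)-actinol; C3' from asymmetric transfer hydrogenation; C6' by suprafacial [3,3] transfer from a temporary C4' carbinol placed trans to C3'–O by epoxidation anti to the silyloxy group; 7E from Heck, 9E from syn-carbometalation, 11E from Takai, 11'Z from thermodynamic elimination, the other chain alkenes from the all-E trienedial.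

Key step: step 15

Assumption: in step 5 the (R,R) ligand is taken to give the R carbinol (ring alkene in the place usually held by an aryl group); should the sense be opposite, the (S,S) ligand is used and nothing else changes.

Step 1
Reactants: 1 (4R,6R)-4-hydroxy-2,2,6-trimethylcyclohexan-1-one (actinol)
Product: 2 (4R,6R)-4-(TBSO)-2,2,6-trimethylcyclohexan-1-one
Conditions: TBSCl, imidazole, DMF, 23 °C
Reagents that add atoms: tert-butyldimethylsilyl chloride, CC(C)(C)[Si](C)(C)Cl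
Why: Imidazole-promoted silylation of the secondary alcohol; the carbinol configuration is untouched.

Step 2
Reactants: 2 (4R,6R)-4-(TBSO)-2,2,6-trimethylcyclohexan-1-one
Product: 3 (4R)-4-(TBSO)-2,6,6-trimethylcyclohex-1-en-1-yl trifluoromethanesulfonate
Conditions: LiN(i-Pr)2, THF, −78 °C; PhNTf2, −78 → 23 °C
Reagents that add atoms: N-phenylbis(trifluoromethanesulfonimide), O=S(=O)(N(c1ccccc1)S(=O)(=O)C(F)(F)F)C(F)(F)F
Why: C2 is quaternary, so the base can enolise only toward C6 and O-sulfonylation of the enolate (enol triflate formation) should give the single tetrasubstituted alkenyl triflate; the C6 stereocentre of 1 is erased on purpose.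

Step 3
Reactants: 3 (4R)-4-(TBSO)-2,6,6-trimethylcyclohex-1-en-1-yl trifluoromethanesulfonate; 4 but-3-en-2-one
Product: 5 (3E)-4-[(4R)-4-(TBSO)-2,6,6-trimethylcyclohex-1-en-1-yl]but-3-en-2-one
Conditions: Pd(OAc)2 (5 mol%), PPh3 (10 mol%), Et3N, DMF, 70 °C
Reagents that add atoms: none
Why: Heck reaction of an alkenyl triflate with an electron-poor monosubstituted alkene: oxidative addition, syn-insertion at the unsubstituted terminus and syn-β-hydride elimination should deliver the conjugated E-dienone (7E).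

Step 4
Reactants: 5 (3E)-4-[(4R)-4-(TBSO)-2,6,6-trimethylcyclohex-1-en-1-yl]but-3-en-2-one
Product: 7 (4R)-4-(TBSO)-1-[(1E)-but-1-en-3-yn-1-yl]-2,6,6-trimethylcyclohex-1-ene, via enol phosphate 6 (not isolated)
Conditions: LiN(i-Pr)2 (1.1 equiv), THF, −78 °C; ClP(O)(OEt)2, −78 → 23 °C; LiN(i-Pr)2 (2.3 equiv), −78 → 23 °C; H2O
Reagents that add atoms: none
Why: Kinetic deprotonation of the acetyl methyl group, O-phosphorylation and base-induced elimination of diethyl phosphate from enol phosphate 6 (methyl ketone to terminal alkyne conversion) should give the enyne without touching the 7E alkene or the silyl ether.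

Step 5
Reactants: 8 2,6,6-trimethylcyclohex-2-ene-1,4-dione (ketoisophorone)
Product: 9 (4R)-4-hydroxy-2,6,6-trimethylcyclohex-2-en-1-one
Conditions: RuCl[(R,R)-TsDPEN](p-cymene) (1 mol%), HCO2H–Et3N (5:2), CH2Cl2, 23 °C
Reagents that add atoms: none
Why: Noyori asymmetric transfer hydrogenation should reduce only the C4 carbonyl, because C1 is flanked by the gem-dimethyl carbon and the methyl-bearing alkene carbon, and the chiral Ru–H/N–H catalyst sets the carbinol centre (the future C3') as R.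

Step 6
Reactants: 9 (4R)-4-hydroxy-2,6,6-trimethylcyclohex-2-en-1-one
Product: 10 (4R)-4-(TBSO)-2,6,6-trimethylcyclohex-2-en-1-one
Conditions: TBSCl, imidazole, DMF, 23 °C
Reagents that add atoms: tert-butyldimethylsilyl chloride, CC(C)(C)[Si](C)(C)Cl
Why: Imidazole-promoted silylation; the ether blocks base-induced tautomerisation of the γ-hydroxy enone and hydroxyl-directed syn epoxidation in the next step.

Step 7
Reactants: 10 (4R)-4-(TBSO)-2,6,6-trimethylcyclohex-2-en-1-one
Product: 11 (1S,5R,6S)-5-(TBSO)-1,3,3-trimethyl-7-oxabicyclo[4.1.0]heptan-2-one (epoxide oxygen trans to the silyloxy group)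
Conditions: 30% aq. H2O2 (3 equiv), NaOH (0.3 equiv), MeOH, 0 °C
Reagents that add atoms: hydrogen peroxide, OO
Why: Weitz–Scheffer nucleophilic epoxidation: hydroperoxide adds to the β-carbon (C4') on the face opposite to the neighbouring C3' silyloxy group and the enolate closes on the same face, so the epoxide should form trans to OTBS and set the temporary C4' configuration.

Step 8
Reactants: 11 (1S,5R,6S)-5-(TBSO)-1,3,3-trimethyl-7-oxabicyclo[4.1.0]heptan-2-one
Product: 13 (1R,6R)-6-(TBSO)-2,4,4-trimethylcyclohex-2-en-1-ol (hydroxy trans to silyloxy), via epoxy hydrazone 12 (not isolated)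
Conditions: N2H4·H2O (3 equiv), AcOH (0.5 equiv), MeOH, 0 → 23 °C
Reagents that add atoms: none
Why: Wharton transposition: the small α-nucleophile hydrazine condenses with the epoxide-activated carbonyl, and fragmentation of epoxy hydrazone 12 with loss of N2 moves the alkene to C5'=C6' while the C4'–O bond of the epoxide is kept, so the carbinol stays trans to OTBS.

Step 9
Reactants: 13 (1R,6R)-6-(TBSO)-2,4,4-trimethylcyclohex-2-en-1-ol
Product: 15 ethyl [(1R,4R)-4-(TBSO)-2,6,6-trimethylcyclohex-2-en-1-yl]acetate, via ketene acetal 14 (not isolated)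
Conditions: MeC(OEt)3 (8 equiv), EtCO2H (0.1 equiv), xylene, 140 °C, EtOH distilled off
Reagents that add atoms: triethyl orthoacetate, CC(OCC)(OCC)OCC
Why: Johnson–Claisen rearrangement: ketene acetal 14 rearranges suprafacially across the ring, so the C6'–C7' bond forms on the face from which the C4'–O bond departs, i.e. trans to the C3' silyloxy group, which sets C6' as R by 1,3-chirality transfer and erases the temporary C4' centre.

Step 10
Reactants: 15 ethyl [(1R,4R)-4-(TBSO)-2,6,6-trimethylcyclohex-2-en-1-yl]acetate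
Product: 16 2-[(1R,4R)-4-(TBSO)-2,6,6-trimethylcyclohex-2-en-1-yl]ethan-1-ol
Conditions: LiAlH4, THF, 0 °C
Reagents that add atoms: none
Why: Hydride reduction of the ester to the primary alcohol; silyl ether, ring alkene and both stereocentres are inert.

Step 11
Reactants: 16 2-[(1R,4R)-4-(TBSO)-2,6,6-trimethylcyclohex-2-en-1-yl]ethan-1-ol
Product: 17 1-iodo-2-[(1R,4R)-4-(TBSO)-2,6,6-trimethylcyclohex-2-en-1-yl]ethane
Conditions: I2, PPh3, imidazole, CH2Cl2, 0 → 23 °C
Reagents that add atoms: iodine, [I][I]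
Why: Appel-type iodination of the primary alcohol by SN2 displacement of the oxyphosphonium group; the imidazole buffer protects the allylic silyl ether.

Step 12
Reactants: 17 1-iodo-2-[(1R,4R)-4-(TBSO)-2,6,6-trimethylcyclohex-2-en-1-yl]ethane; 18 3-bromofuran-2(5H)-one
Product: 20 3-{2-[(1R,4R)-4-(TBSO)-2,6,6-trimethylcyclohex-2-en-1-yl]ethyl}furan-2(5H)-one, via alkylzinc iodide 19 (not isolated)
Conditions: Zn dust, LiCl, THF, 40 °C; then 18, Pd(OAc)2 (2 mol%), SPhos (4 mol%), THF, 23 °C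
Reagents that add atoms: none
Why: Negishi sp3–sp2 coupling: zinc inserts into the primary C–I bond and alkylzinc iodide 19 couples under zerovalent palladium catalysis with the α-bromo enoate C–Br bond of 18, which brings in the butenolide ring intact and forms C8'–C9'.

Step 13
Reactants: 20 3-{2-[(1R,4R)-4-(TBSO)-2,6,6-trimethylcyclohex-2-en-1-yl]ethyl}furan-2(5H)-one; 21 (2E,4E,6E)-2,7-dimethylocta-2,4,6-trienedial
Product: 24 (2E,4E,6E)-8-[(2Z)-4-{2-[(1R,4R)-4-(TBSO)-2,6,6-trimethylcyclohex-2-en-1-yl]ethyl}-5-oxofuran-2(5H)-ylidene]-2,7-dimethylocta-2,4,6-trienal, via silyloxyfuran 22 (not isolated), via silyl aldol adduct 23 (not isolated)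
Conditions: TBSOTf (1.3 equiv), i-Pr2NEt (3 equiv), CH2Cl2, 0 °C; 21 (3 equiv), −78 → 0 °C; then DBU (2 equiv), 23 °C, dark
Reagents that add atoms: none
Why: One-pot vinylogous Mukaiyama aldol addition/E1cB elimination: silyloxyfuran 22 attacks one aldehyde group of the excess dialdehyde through its γ-carbon, and DBU expels silanolate from adduct 23 by way of the extended enolate to give the thermodynamically preferred Z-ylidene isomer (chain syn to the ring oxygen, 11'Z).

Step 14
Reactants: 24 (2E,4E,6E)-8-[(2Z)-4-{2-[(1R,4R)-4-(TBSO)-2,6,6-trimethylcyclohex-2-en-1-yl]ethyl}-5-oxofuran-2(5H)-ylidene]-2,7-dimethylocta-2,4,6-trienal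
Product: 25 (5Z)-3-{2-[(1R,4R)-4-(TBSO)-2,6,6-trimethylcyclohex-2-en-1-yl]ethyl}-5-[(2E,4E,6E,8E)-9-iodo-2,7-dimethylnona-2,4,6,8-tetraen-1-ylidene]furan-2(5H)-one
Conditions: CrCl2 (8 equiv), CHI3 (3 equiv), THF–1,4-dioxane (1:6), 0 → 23 °C, dark
Reagents that add atoms: iodoform, IC(I)I
Why: Takai iodo-olefination: the geminal dichromium species from CHI3 and CrCl2 adds only to the aldehyde and eliminates through the anti arrangement to give the E-iodoalkene (11E), leaving lactone and silyl ether alone.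

Step 15
Reactants: 7 (4R)-4-(TBSO)-1-[(1E)-but-1-en-3-yn-1-yl]-2,6,6-trimethylcyclohex-1-ene; 25 (5Z)-3-{2-[(1R,4R)-4-(TBSO)-2,6,6-trimethylcyclohex-2-en-1-yl]ethyl}-5-[(2E,4E,6E,8E)-9-iodo-2,7-dimethylnona-2,4,6,8-tetraen-1-ylidene]furan-2(5H)-one
Product: 28 (5Z)-3-{2-[(1R,4R)-4-(TBSO)-2,6,6-trimethylcyclohex-2-en-1-yl]ethyl}-5-[(2E,4E,6E,8E,10E,12E)-13-[(4R)-4-(TBSO)-2,6,6-trimethylcyclohex-1-en-1-yl]-2,7,11-trimethyltrideca-2,4,6,8,10,12-hexaen-1-ylidene]furan-2(5H)-one, via alkenylalane 26 (not isolated), via alkenylzinc chloride 27 (not isolated)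
Conditions: 7 (1.5 equiv), AlMe3 (3 equiv), Cp2ZrCl2 (0.5 equiv), ClCH2CH2Cl, 23 °C; volatiles removed in vacuo; THF, ZnCl2 (1.5 equiv); then 25 (1 equiv), Pd2(dba)3 (2.5 mol%), P(2-furyl)3 (10 mol%), THF–DMF, 23 °C, dark
Reagents that add atoms: trimethylaluminium, C[Al](C)C
Why: Cp2ZrCl2-assisted syn-methylalumination of the terminal alkyne of 7 places CH3 on the internal carbon C9 and aluminium on C10 (alane 26), Al-to-Zn exchange gives 27, and zerovalent palladium formed from Pd2(dba)3 inserts into the C11–I bond of 25, transmetalates with 27 and reductively eliminates with retention at both sp2 carbons to forge C10–C11. The closest known reaction type is the one-pot zirconium-catalysed carboalumination/Pd–Zn Negishi alkenyl–alkenyl coupling used for retinoid and carotenoid polyenes. No ring is closed and no stereocentre is formed; the controlled elements are alkene geometries: 9E follows from the syn addition across C9≡C10 and 11E is carried over from 25. The step needs methyl delivery to the internal alkyne carbon, secured by the terminal alkyne polarised by the conjugated C7=C8 vinyl group, and reaction at the C–I bond in the presence of the lactone carbonyl, secured by the mild alkenylzinc nucleophile, fast oxidative addition into the iodide and removal of excess AlMe3 before 25 is added. The Z-ylidenebutenolide and the all-E polyene should survive because the coupling runs at ambient temperature in the dark.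

Step 16
Reactants: 28 bis-TBS ether from step 15
Product: 29 (5Z)-3-{2-[(1R,4R)-4-hydroxy-2,6,6-trimethylcyclohex-2-en-1-yl]ethyl}-5-[(2E,4E,6E,8E,10E,12E)-13-[(4R)-4-hydroxy-2,6,6-trimethylcyclohex-1-en-1-yl]-2,7,11-trimethyltrideca-2,4,6,8,10,12-hexaen-1-ylidene]furan-2(5H)-one (CNP0242041.1)
Conditions: Bu4NF (6 equiv), AcOH (6 equiv), THF, 0 → 23 °C, dark, argon
Reagents that add atoms: none
Why: Fluoride-induced cleavage of both Si–O bonds (desilylation); buffering with AcOH should suppress base-induced opening or isomerisation of the ylidenebutenolide and avoid acid ionisation of the allylic C3' alcohol, and no stereocentre is touched.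

Compound list
1 | (4R,6R)-4-hydroxy-2,2,6-trimethylcyclohexan-1-one (actinol) | O=C1[C@H](C)C[C@@H](O)CC1(C)C | starting material
2 | (4R,6R)-4-(TBSO)-2,2,6-trimethylcyclohexan-1-one | O=C1[C@H](C)C[C@@H](O[Si](C)(C)C(C)(C)C)CC1(C)C | intermediate
3 | (4R)-4-(TBSO)-2,6,6-trimethylcyclohex-1-en-1-yl trifluoromethanesulfonate | FC(F)(F)S(=O)(=O)OC1=C(C)C[C@@H](O[Si](C)(C)C(C)(C)C)CC1(C)C | intermediate
4 | but-3-en-2-one | CC(=O)C=C | starting material
5 | (3E)-4-[(4R)-4-(TBSO)-2,6,6-trimethylcyclohex-1-en-1-yl]but-3-en-2-one | CC(=O)/C=C/C1=C(C)C[C@@H](O[Si](C)(C)C(C)(C)C)CC1(C)C | intermediate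
6 | (3E)-4-[(4R)-4-(TBSO)-2,6,6-trimethylcyclohex-1-en-1-yl]buta-1,3-dien-2-yl diethyl phosphate | C=C(OP(=O)(OCC)OCC)/C=C/C1=C(C)C[C@@H](O[Si](C)(C)C(C)(C)C)CC1(C)C | intermediate (not isolated)
7 | (4R)-4-(TBSO)-1-[(1E)-but-1-en-3-yn-1-yl]-2,6,6-trimethylcyclohex-1-ene | C#C/C=C/C1=C(C)C[C@@H](O[Si](C)(C)C(C)(C)C)CC1(C)C | intermediate
8 | 2,6,6-trimethylcyclohex-2-ene-1,4-dione (ketoisophorone) | CC1=CC(=O)CC(C)(C)C1=O | starting material
9 | (4R)-4-hydroxy-2,6,6-trimethylcyclohex-2-en-1-one | CC1=C[C@H](O)CC(C)(C)C1=O | intermediate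
10 | (4R)-4-(TBSO)-2,6,6-trimethylcyclohex-2-en-1-one | CC1=C[C@H](O[Si](C)(C)C(C)(C)C)CC(C)(C)C1=O | intermediate
11 | (1S,5R,6S)-5-(TBSO)-1,3,3-trimethyl-7-oxabicyclo[4.1.0]heptan-2-one (epoxide trans to silyloxy) | C[C@]12O[C@H]1[C@H](O[Si](C)(C)C(C)(C)C)CC(C)(C)C2=O | intermediate
12 | hydrazone of 11 (C=N–NH2 in place of C=O, configuration unchanged) | C[C@]12O[C@H]1[C@H](O[Si](C)(C)C(C)(C)C)CC(C)(C)C2=NN | intermediate (not isolated)
13 | (1R,6R)-6-(TBSO)-2,4,4-trimethylcyclohex-2-en-1-ol (hydroxy trans to silyloxy) | CC1=CC(C)(C)C[C@@H](O[Si](C)(C)C(C)(C)C)[C@@H]1O | intermediate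
14 | (1R,6R)-6-(TBSO)-1-[(1-ethoxyethenyl)oxy]-2,4,4-trimethylcyclohex-2-ene | CC1=CC(C)(C)C[C@@H](O[Si](C)(C)C(C)(C)C)[C@@H]1OC(=C)OCC | intermediate (not isolated)
15 | ethyl [(1R,4R)-4-(TBSO)-2,6,6-trimethylcyclohex-2-en-1-yl]acetate | CC1=C[C@H](O[Si](C)(C)C(C)(C)C)CC(C)(C)[C@H]1CC(=O)OCC | intermediate
16 | 2-[(1R,4R)-4-(TBSO)-2,6,6-trimethylcyclohex-2-en-1-yl]ethan-1-ol | CC1=C[C@H](O[Si](C)(C)C(C)(C)C)CC(C)(C)[C@H]1CCO | intermediate
17 | 1-iodo-2-[(1R,4R)-4-(TBSO)-2,6,6-trimethylcyclohex-2-en-1-yl]ethane | CC1=C[C@H](O[Si](C)(C)C(C)(C)C)CC(C)(C)[C@H]1CCI | intermediate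
18 | 3-bromofuran-2(5H)-one | O=C1OCC=C1Br | starting material
19 | {2-[(1R,4R)-4-(TBSO)-2,6,6-trimethylcyclohex-2-en-1-yl]ethyl}zinc iodide | CC1=C[C@H](O[Si](C)(C)C(C)(C)C)CC(C)(C)[C@H]1CC[Zn]I | intermediate (not isolated)
20 | 3-{2-[(1R,4R)-4-(TBSO)-2,6,6-trimethylcyclohex-2-en-1-yl]ethyl}furan-2(5H)-one | CC1=C[C@H](O[Si](C)(C)C(C)(C)C)CC(C)(C)[C@H]1CCC1=CCOC1=O | intermediate
21 | (2E,4E,6E)-2,7-dimethylocta-2,4,6-trienedial | O=C/C(C)=C/C=C/C=C(C)/C=O | starting material
22 | 2-(TBSO)-3-{2-[(1R,4R)-4-(TBSO)-2,6,6-trimethylcyclohex-2-en-1-yl]ethyl}furan | CC1=C[C@H](O[Si](C)(C)C(C)(C)C)CC(C)(C)[C@H]1CCc1ccoc1O[Si](C)(C)C(C)(C)C | intermediate (not isolated)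
23 | 5-[(2E,4E,6E)-1-(TBSO)-2,7-dimethyl-8-oxoocta-2,4,6-trienyl]-3-{2-[(1R,4R)-4-(TBSO)-2,6,6-trimethylcyclohex-2-en-1-yl]ethyl}furan-2(5H)-one (diastereomer mixture at the two new sp3 carbons) | CC1=C[C@H](O[Si](C)(C)C(C)(C)C)CC(C)(C)[C@H]1CCC1=CC(OC1=O)C(O[Si](C)(C)C(C)(C)C)/C(C)=C/C=C/C=C(C)/C=O | intermediate (not isolated)
24 | (2E,4E,6E)-8-[(2Z)-4-{2-[(1R,4R)-4-(TBSO)-2,6,6-trimethylcyclohex-2-en-1-yl]ethyl}-5-oxofuran-2(5H)-ylidene]-2,7-dimethylocta-2,4,6-trienal | CC1=C[C@H](O[Si](C)(C)C(C)(C)C)CC(C)(C)[C@H]1CCC1=C/C(=C/C(C)=C/C=C/C=C(C)/C=O)OC1=O | intermediate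
25 | (5Z)-3-{2-[(1R,4R)-4-(TBSO)-2,6,6-trimethylcyclohex-2-en-1-yl]ethyl}-5-[(2E,4E,6E,8E)-9-iodo-2,7-dimethylnona-2,4,6,8-tetraen-1-ylidene]furan-2(5H)-one | CC1=C[C@H](O[Si](C)(C)C(C)(C)C)CC(C)(C)[C@H]1CCC1=C/C(=C/C(C)=C/C=C/C=C(C)/C=C/I)OC1=O | intermediate
26 | dimethyl{(1E,3E)-2-methyl-4-[(4R)-4-(TBSO)-2,6,6-trimethylcyclohex-1-en-1-yl]buta-1,3-dien-1-yl}alane | C[Al](C)/C=C(C)/C=C/C1=C(C)C[C@@H](O[Si](C)(C)C(C)(C)C)CC1(C)C | intermediate (not isolated)
27 | chloro{(1E,3E)-2-methyl-4-[(4R)-4-(TBSO)-2,6,6-trimethylcyclohex-1-en-1-yl]buta-1,3-dien-1-yl}zinc | Cl[Zn]/C=C(C)/C=C/C1=C(C)C[C@@H](O[Si](C)(C)C(C)(C)C)CC1(C)C | intermediate (not isolated)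
28 | (5Z)-3-{2-[(1R,4R)-4-(TBSO)-2,6,6-trimethylcyclohex-2-en-1-yl]ethyl}-5-[(2E,4E,6E,8E,10E,12E)-13-[(4R)-4-(TBSO)-2,6,6-trimethylcyclohex-1-en-1-yl]-2,7,11-trimethyltrideca-2,4,6,8,10,12-hexaen-1-ylidene]furan-2(5H)-one | CC1=C[C@H](O[Si](C)(C)C(C)(C)C)CC(C)(C)[C@H]1CCC1=C/C(=C/C(C)=C/C=C/C=C(C)/C=C/C=C(C)/C=C/C2=C(C)C[C@@H](O[Si](C)(C)C(C)(C)C)CC2(C)C)OC1=O | intermediate
29 | (5Z)-3-{2-[(1R,4R)-4-hydroxy-2,6,6-trimethylcyclohex-2-en-1-yl]ethyl}-5-[(2E,4E,6E,8E,10E,12E)-13-[(4R)-4-hydroxy-2,6,6-trimethylcyclohex-1-en-1-yl]-2,7,11-trimethyltrideca-2,4,6,8,10,12-hexaen-1-ylidene]furan-2(5H)-one | CC1=C[C@H](O)CC(C)(C)[C@H]1CCC1=C/C(=C/C(C)=C/C=C/C=C(C)/C=C/C=C(C)/C=C/C2=C(C)C[C@@H](O)CC2(C)C)OC1=O | target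

Total step count: 16 (fragment 1: steps 1–4; fragment 2: steps 5–14; union and deprotection: steps 15–16).
Longest linear sequence: 12 steps (steps 5–16, from ketoisophorone).

Steps most likely to fail

Risk at step 15. Methyl transfer from residual methylaluminium or methylzinc species to the iodide, addition of the aluminium or zinc organometallics to the ylidenebutenolide, or light- and palladium-induced geometric scrambling of the pentaenyl iodide may erode the union. The fallback sets out from 7 (with 25 as partner) and comes back at 28. The same methylalumination is run, but alane 26 is quenched with I2 to give (4R)-4-(TBSO)-1-[(1E,3E)-4-iodo-3-methylbuta-1,3-dien-1-yl]-2,6,6-trimethylcyclohex-1-ene F1. Iodine–lithium exchange (t-BuLi, Et2O, −78 °C) and trapping with Bu3SnCl should give tributyl{(1E,3E)-2-methyl-4-[(4R)-4-(TBSO)-2,6,6-trimethylcyclohex-1-en-1-yl]buta-1,3-dien-1-yl}stannane F2. This isolable, neutral nucleophile is joined to 25 by a Stille coupling (Pd2(dba)3, AsPh3, NMP, 23 °C, dark) to give 28.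

Risk at step 14. Over-reduction or geometric scrambling of the electron-poor polyenyl lactone by excess CrCl2, and incomplete E-selectivity at the new iodoalkene on a substrate whose isomers are hard to separate, may spoil the iodide. The fallback sets out from 21 and 20 and comes back at 25, bypassing 24. The iodo-olefination is moved to the robust dialdehyde: 21 (in excess) with CrCl2 and CHI3 in THF–dioxane should give (2E,4E,6E,8E)-9-iodo-2,7-dimethylnona-2,4,6,8-tetraenal F3, which can be purified to geometric homogeneity at small-molecule stage. Butenolide 20 is then condensed with F3 under the conditions of step 13, by way of 22 and the silyl aldol adduct 5-[(2E,4E,6E,8E)-1-(TBSO)-9-iodo-2,7-dimethylnona-2,4,6,8-tetraenyl]-3-{2-[(1R,4R)-4-(TBSO)-2,6,6-trimethylcyclohex-2-en-1-yl]ethyl}furan-2(5H)-one F4, and DBU elimination gives 25 directly.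

Risk at step 3. Migratory insertion of the congested tetrasubstituted alkenylpalladium into the enone may be so slow that reduction of the triflate and oligomerisation of the enone outrun the coupling. The fallback sets out from 3 and comes back at 5. Palladium-catalysed formylation (Pd(PPh3)4, CO, Bu3SnH, THF, 50 °C), in which CO insertion replaces alkene insertion, should give (4R)-4-(TBSO)-2,6,6-trimethylcyclohex-1-ene-1-carbaldehyde F5. Horner–Wadsworth–Emmons olefination of this aldehyde with diethyl (2-oxopropyl)phosphonate (NaH, THF, 0 → 23 °C) then gives the E-enone 5.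

Further compounds
F1 | step 15 | (4R)-4-(TBSO)-1-[(1E,3E)-4-iodo-3-methylbuta-1,3-dien-1-yl]-2,6,6-trimethylcyclohex-1-ene | I/C=C(C)/C=C/C1=C(C)C[C@@H](O[Si](C)(C)C(C)(C)C)CC1(C)C
F2 | step 15 | tributyl{(1E,3E)-2-methyl-4-[(4R)-4-(TBSO)-2,6,6-trimethylcyclohex-1-en-1-yl]buta-1,3-dien-1-yl}stannane | CCCC[Sn](CCCC)(CCCC)/C=C(C)/C=C/C1=C(C)C[C@@H](O[Si](C)(C)C(C)(C)C)CC1(C)C
F3 | step 14 | (2E,4E,6E,8E)-9-iodo-2,7-dimethylnona-2,4,6,8-tetraenal | O=C/C(C)=C/C=C/C=C(C)/C=C/I
F4 | step 14 | 5-[(2E,4E,6E,8E)-1-(TBSO)-9-iodo-2,7-dimethylnona-2,4,6,8-tetraenyl]-3-{2-[(1R,4R)-4-(TBSO)-2,6,6-trimethylcyclohex-2-en-1-yl]ethyl}furan-2(5H)-one (diastereomer mixture) | CC1=C[C@H](O[Si](C)(C)C(C)(C)C)CC(C)(C)[C@H]1CCC1=CC(OC1=O)C(O[Si](C)(C)C(C)(C)C)/C(C)=C/C=C/C=C(C)/C=C/I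
F5 | step 3 | (4R)-4-(TBSO)-2,6,6-trimethylcyclohex-1-ene-1-carbaldehyde | O=CC1=C(C)C[C@@H](O[Si](C)(C)C(C)(C)C)CC1(C)C
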